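**Retrosynthetic overview**
1. Target 20 ← Z-oxocene 19 (epoxidation) ← ring-closing metathesis of the 8α-O-allyl ether 18 ← 3β-bromoambreinolide 15 (MeLi, Wittig, O-allylation).
2. 15 ← proton-initiated cationic bicyclization of the monocyclic bromo ester 14: ring B (C9–C10) and the δ-lactone (C8–O) form together and set C8, C9 and C10.
3. 14 ← Diels–Alder adduct 10: ring A is assembled from diene 6 (C2, C1, C10, C5) and enal 9 (C3, C4), which forms C2–C3 and C4–C5.
4. Enabling feature: once ring B is opened at C9–C10, ring A carries a C1=C10 double bond, so it is a cyclohexene whose saturated C3(Br)–C4(Me2) edge lies opposite the olefin. One C4 methyl is carried as a formyl group (activation), and the C3 bromine as the epimeric benzoate.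
5. Ring order: A (step 5), then B with the lactone (step 9), then the eight-membered ether (step 13), then the oxirane (step 14).

Key step: step 5

Remark: atoms are numbered as in labdane (C1–C20). The sense of induction of the catalyst in step 5 is taken from the usual model for 2-substituted enals; if it proved opposite, the catalyst made from (R)-diphenylprolinol would be used and nothing else would change.

**Step 1**
Reactants: 1 geranyl bromide; 2 tert-butyl acetate
Product: 3 tert-butyl (4E)-5,9-dimethyldeca-4,8-dienoate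
Conditions: LiN(i-Pr)2, THF, −78 °C; then 1, DMPU, −78 → 0 °C
Reagents that add atoms: none
Why: Alkylation of the lithium ester enolate with the primary allylic bromide (SN2) should give 3 with the E olefin of the geranyl unit untouched; no stereocenter is formed.

**Step 2**
Reactants: 3 tert-butyl (4E)-5,9-dimethyldeca-4,8-dienoate
Product: 5 tert-butyl (4E,8E)-5,9-dimethyl-10-oxodeca-4,8-dienoate, via allylic alcohol 4 (not isolated)
Conditions: SeO2 (0.3 equiv), t-BuOOH, salicylic acid (cat.), CH2Cl2, rt; then MnO2, CH2Cl2, rt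
Reagents that add atoms: tert-butyl hydroperoxide, CC(C)(C)OO (oxygen relayed by SeO2)
Why: Allylic oxidation with selenium dioxide (ene reaction, then [2,3]-sigmatropic shift) should attack the E-methyl group of the terminal, least hindered trisubstituted olefin, and MnO2 then oxidises the allylic alcohol to the E enal; no stereocenter is formed.

**Step 3**
Reactants: 5 tert-butyl (4E,8E)-5,9-dimethyl-10-oxodeca-4,8-dienoate
Product: 6 tert-butyl (4E,8E)-5,9-dimethylundeca-4,8,10-trienoate
Conditions: Ph3PCH3Br, KOtBu, THF, 0 °C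
Reagents that add atoms: methyltriphenylphosphonium bromide, C[P+](c1ccccc1)(c1ccccc1)c1ccccc1.[Br-]
Why: Wittig methylenation of the aldehyde should give the terminal 1,3-diene without touching the E trisubstituted olefins or the tert-butyl ester.

**Step 4**
Reactants: 7 (2E)-3-ethoxy-2-methylprop-2-enal
Product: 9 (1E)-2-methyl-3-oxoprop-1-en-1-yl benzoate, via sodium enolate 8 (not isolated)
Conditions: NaOH (1.0 equiv), H2O, rt, evaporate; then BzCl, THF, 0 °C
Reagents that add atoms: sodium hydroxide, [Na+].[OH-]; benzoyl chloride, O=C(Cl)c1ccccc1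
Why: Hydroxide displaces ethoxide from the vinylogous ester by addition–elimination and the malonaldehyde enolate is then O-acylated (Schotten–Baumann-type acylation), the extended enolate giving the E enol benzoate.

**Step 5**
Reactants: 6 tert-butyl (4E,8E)-5,9-dimethylundeca-4,8,10-trienoate; 9 (1E)-2-methyl-3-oxoprop-1-en-1-yl benzoate
Product: 10 tert-butyl (4E)-7-[(1R,5R,6R)-5-(benzoyloxy)-6-formyl-2,6-dimethylcyclohex-2-en-1-yl]-5-methylhept-4-enoate
Conditions: (S)-3,3-diphenyl-1-(2-methylphenyl)tetrahydro-1H,3H-pyrrolo[1,2-c][1,3,2]oxazaborole·HN(SO2CF3)2 (20 mol %), CH2Cl2, −78 → −20 °C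
Reagents that add atoms: none
Why: Catalytic enantioselective Diels–Alder reaction: the chiral oxazaborolidinium ion binds the formyl oxygen of 9, and the s-cis diene of 6 adds in a concerted, asynchronous [4+2] in which the unsubstituted terminus C2 bonds first to the oxygen-stabilised β-carbon C3 and C5 then closes onto the formyl-bearing carbon C4. The closest known reactions are oxazaborolidinium-catalysed Diels–Alder additions of 2-methylacrolein-type enals to acyclic dienes and Lewis-acid Diels–Alder reactions of trisubstituted α-methyl enals with trialkyl dienes. Ring A is closed as a cyclohexene by an intermolecular suprafacial–suprafacial cycloaddition that leaves the C1=C10 olefin. C5 is set by the catalyst, which leaves one face of the bound enal open; the C3–O centre is fixed relative to C5 by the E geometry of both partners and the endo position of the formyl group (benzoate exo, hence trans to the side chain, 3α), and C4 is a temporary stereocenter that disappears in step 6. The step needs "ortho" regioselectivity (C4 to C5), which the 1-alkyl substituent of the diene and the polarisation of the vinylogous acyl dienophile should secure, and endo selectivity, which Lewis-acid activation of the formyl group should secure.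

**Step 6**
Reactants: 10 tert-butyl (4E)-7-[(1R,5R,6R)-5-(benzoyloxy)-6-formyl-2,6-dimethylcyclohex-2-en-1-yl]-5-methylhept-4-enoate
Product: 12 tert-butyl (4E)-7-[(1R,5R)-5-(benzoyloxy)-2,6,6-trimethylcyclohex-2-en-1-yl]-5-methylhept-4-enoate, via tosylhydrazone 11 (not isolated)
Conditions: TsNHNH2, THF, 4 Å MS, rt; then catecholborane, CHCl3, 0 °C; then NaOAc·3H2O, 60 °C
Reagents that add atoms: 4-methylbenzenesulfonohydrazide, Cc1ccc(cc1)S(=O)(=O)NN (its atoms stay in 11 only; 12 gains hydrogen only)
Why: Reductive deoxygenation of the aldehyde through its tosylhydrazone (Caglioti-type reduction, catecholborane variant): hydride adds to C=N and acetate-induced loss of sulfinate and N2 leaves a methyl group, so C4 becomes the gem-dimethyl carbon while C3 and C5 are untouched.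

**Step 7**
Reactants: 12 tert-butyl (4E)-7-[(1R,5R)-5-(benzoyloxy)-2,6,6-trimethylcyclohex-2-en-1-yl]-5-methylhept-4-enoate
Product: 13 tert-butyl (4E)-7-[(1R,5R)-5-hydroxy-2,6,6-trimethylcyclohex-2-en-1-yl]-5-methylhept-4-enoate
Conditions: K2CO3 (cat.), MeOH, 40 °C
Reagents that add atoms: none
Why: Base-catalysed transesterification with methanol should remove the benzoate and leave the hindered tert-butyl ester; C3 keeps its configuration because only the acyl–oxygen bond is broken.

**Step 8**
Reactants: 13 tert-butyl (4E)-7-[(1R,5R)-5-hydroxy-2,6,6-trimethylcyclohex-2-en-1-yl]-5-methylhept-4-enoate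
Product: 14 tert-butyl (4E)-7-[(1R,5S)-5-bromo-2,6,6-trimethylcyclohex-2-en-1-yl]-5-methylhept-4-enoate
Conditions: CBr4, PPh3, 2,6-lutidine, CH2Cl2, 0 °C → rt
Reagents that add atoms: carbon tetrabromide, BrC(Br)(Br)Br
Why: Appel reaction: bromide displaces the alkoxyphosphonium group in an SN2 step with inversion, turning the 3α-alcohol into the 3β-bromide (cis to the C5 side chain); the flexible monocyclic ring and buffered, non-ionising conditions are meant to suppress Wagner–Meerwein shifts at this neopentyl centre.

**Step 9**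
Reactants: 14 tert-butyl (4E)-7-[(1R,5S)-5-bromo-2,6,6-trimethylcyclohex-2-en-1-yl]-5-methylhept-4-enoate
Product: 15 3β-bromoambreinolide (3β-bromo-8α,13-epoxy-14,15,16-trinorlabdan-13-one; 5α-H, 9α-H, 8β-CH3, 10β-CH3)
Conditions: ClSO3H (3 equiv), 2-nitropropane, −78 °C; then aq. NaHCO3
Reagents that add atoms: none
Why: Proton-initiated cationic polyene cyclization: Markovnikov protonation of the C1=C10 olefin gives the tertiary C10 cation, the E C8=C9 olefin adds through a chair transition state anti to the axial 4β-methyl (6-endo closure, trans ring fusion, 10β-methyl, 9α-H), and the ester carbonyl oxygen traps the C8 cation anti to the new C9–C10 bond with loss of isobutene (8α-O, 8β-methyl).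

**Step 10**
Reactants: 15 3β-bromoambreinolide
Product: 16 3β-bromo-8α-hydroxy-14,15-dinorlabdan-13-one
Conditions: MeLi (1.3 equiv), THF, −78 °C; then H2O
Reagents that add atoms: methyllithium, [Li]C
Why: Addition of methyllithium to the δ-lactone should stop at the lactolate at low temperature and give the methyl ketone (in equilibrium with its cyclic hemiketal) on work-up; the equatorial neopentyl bromide has no anti-periplanar hydrogen and should survive.

**Step 11**
Reactants: 16 3β-bromo-8α-hydroxy-14,15-dinorlabdan-13-one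
Product: 17 3β-bromo-14,15-dinorlabd-13(16)-en-8α-ol
Conditions: Ph3PCH3Br (4 equiv), KOtBu (4 equiv), toluene/THF, 0 → 60 °C
Reagents that add atoms: methyltriphenylphosphonium bromide, C[P+](c1ccccc1)(c1ccccc1)c1ccccc1.[Br-]
Why: Wittig methylenation of the methyl ketone, whose open form is drained from the hemiketal equilibrium by excess ylide, should install the 1,1-disubstituted olefin; no stereocenter is touched.

**Step 12**
Reactants: 17 3β-bromo-14,15-dinorlabd-13(16)-en-8α-ol
Product: 18 3β-bromo-8α-(prop-2-en-1-yloxy)-14,15-dinorlabd-13(16)-ene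
Conditions: KH, allyl bromide, 18-crown-6 (cat.), THF, 0 °C → rt
Reagents that add atoms: allyl bromide, C=CCBr
Why: Williamson etherification of the tertiary potassium alkoxide with the reactive allylic bromide; C8 keeps its configuration because the C8–O bond is not broken.

**Step 13**
Reactants: 18 3β-bromo-8α-(prop-2-en-1-yloxy)-14,15-dinorlabd-13(16)-ene
Product: 19 (13Z)-3β-bromo-8α,15-epoxylabd-13-ene
Conditions: second-generation Grubbs catalyst RuCl2(=CHPh)(PCy3)(H2IMes) (10 mol %), toluene (2 mM), 80 °C
Reagents that add atoms: none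
Why: Ring-closing olefin metathesis between the allyl ether and the 1,1-disubstituted olefin, helped by the gauche arrangement of the two trans-diequatorial chains on C8 and C9, should close the eight-membered ether; the ring size enforces the Z trisubstituted olefin.

**Step 14**
Reactants: 19 (13Z)-3β-bromo-8α,15-epoxylabd-13-ene
Product: 20 (13R,14S)-3β-bromo-8α,15:13,14-diepoxylabdane (target)
Conditions: dimethyldioxirane, acetone, −20 → 0 °C
Reagents that add atoms: dimethyldioxirane, CC1(C)OO1
Why: Epoxidation with dimethyldioxirane is a stereospecific syn addition (methyl and H stay cis) and should occur on the outer face of the tub-shaped oxocene in the conformer that keeps C15 anti to the axial 8β-methyl and C12 anti to C10, which gives the 13R,14S oxirane.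

**Compound list**
1 | geranyl bromide | CC(C)=CCC/C(C)=C/CBr | starting material
2 | tert-butyl acetate | CC(=O)OC(C)(C)C | starting material
3 | tert-butyl (4E)-5,9-dimethyldeca-4,8-dienoate | CC(C)=CCC/C(C)=C/CCC(=O)OC(C)(C)C | intermediate
4 | tert-butyl (4E,8E)-10-hydroxy-5,9-dimethyldeca-4,8-dienoate | OC/C(C)=C/CC/C(C)=C/CCC(=O)OC(C)(C)C | intermediate
5 | tert-butyl (4E,8E)-5,9-dimethyl-10-oxodeca-4,8-dienoate | O=C/C(C)=C/CC/C(C)=C/CCC(=O)OC(C)(C)C | intermediate
6 | tert-butyl (4E,8E)-5,9-dimethylundeca-4,8,10-trienoate | C=C/C(C)=C/CC/C(C)=C/CCC(=O)OC(C)(C)C | intermediate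
7 | (2E)-3-ethoxy-2-methylprop-2-enal (3-ethoxymethacrolein) | CCO/C=C(\C)C=O | starting material
8 | sodium (1E)-2-methyl-3-oxoprop-1-en-1-olate | [Na+].[O-]/C=C(\C)C=O | intermediate
9 | (1E)-2-methyl-3-oxoprop-1-en-1-yl benzoate | O=C/C(C)=C/OC(=O)c1ccccc1 | intermediate
10 | tert-butyl (4E)-7-[(1R,5R,6R)-5-(benzoyloxy)-6-formyl-2,6-dimethylcyclohex-2-en-1-yl]-5-methylhept-4-enoate (formyl cis, benzoate trans to the side chain) | C[C@]1(C=O)[C@H](OC(=O)c2ccccc2)CC=C(C)[C@H]1CC/C(C)=C/CCC(=O)OC(C)(C)C | intermediate
11 | 4-methylbenzenesulfonylhydrazone of 10 (E at C=N) | C[C@]1(/C=N/NS(=O)(=O)c2ccc(C)cc2)[C@H](OC(=O)c2ccccc2)CC=C(C)[C@H]1CC/C(C)=C/CCC(=O)OC(C)(C)C | intermediate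
12 | tert-butyl (4E)-7-[(1R,5R)-5-(benzoyloxy)-2,6,6-trimethylcyclohex-2-en-1-yl]-5-methylhept-4-enoate | CC1(C)[C@H](OC(=O)c2ccccc2)CC=C(C)[C@H]1CC/C(C)=C/CCC(=O)OC(C)(C)C | intermediate
13 | tert-butyl (4E)-7-[(1R,5R)-5-hydroxy-2,6,6-trimethylcyclohex-2-en-1-yl]-5-methylhept-4-enoate | CC1(C)[C@H](O)CC=C(C)[C@H]1CC/C(C)=C/CCC(=O)OC(C)(C)C | intermediate
14 | tert-butyl (4E)-7-[(1R,5S)-5-bromo-2,6,6-trimethylcyclohex-2-en-1-yl]-5-methylhept-4-enoate | CC1(C)[C@@H](Br)CC=C(C)[C@H]1CC/C(C)=C/CCC(=O)OC(C)(C)C | intermediate
15 | 3β-bromoambreinolide (3β-bromo-8α,13-epoxy-14,15,16-trinorlabdan-13-one) | CC1(C)[C@@H](Br)CC[C@]2(C)[C@H]3CCC(=O)O[C@]3(C)CC[C@@H]12 | intermediate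
16 | 3β-bromo-8α-hydroxy-14,15-dinorlabdan-13-one (open form of the hemiketal) | CC1(C)[C@@H](Br)CC[C@]2(C)[C@@H](CCC(C)=O)[C@](C)(O)CC[C@@H]12 | intermediate
17 | 3β-bromo-14,15-dinorlabd-13(16)-en-8α-ol | CC1(C)[C@@H](Br)CC[C@]2(C)[C@@H](CCC(C)=C)[C@](C)(O)CC[C@@H]12 | intermediate
18 | 3β-bromo-8α-(prop-2-en-1-yloxy)-14,15-dinorlabd-13(16)-ene | CC1(C)[C@@H](Br)CC[C@]2(C)[C@@H](CCC(C)=C)[C@](C)(OCC=C)CC[C@@H]12 | intermediate
19 | (13Z)-3β-bromo-8α,15-epoxylabd-13-ene | CC1(C)[C@@H](Br)CC[C@]2(C)[C@H]3CC/C(C)=C\CO[C@]3(C)CC[C@@H]12 | intermediate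
20 | (13R,14S)-3β-bromo-8α,15:13,14-diepoxylabdane | CC1(C)[C@@H](Br)CC[C@]2(C)[C@H]3CC[C@@]4(C)O[C@H]4CO[C@]3(C)CC[C@@H]12 | target

**Step count**
Total: 14 steps. Longest linear sequence: 13 steps (steps 1–3 and 5–14); step 4 is a one-step side branch.

**Steps most likely to fail**

Step 5. The cycloaddition may be too slow at the substituted C5 terminus, the trisubstituted enal being a sluggish dienophile for a trialkyl diene, and regio- and endo-control may erode at the temperature then needed. The fallback sets out from 5 and returns at 12. Addition of MeMgBr to the formyl group of 5 at −78 °C would give the allylic alcohol F1, MnO2 would oxidise it to the methyl enone F2, and TIPSOTf/Et3N would convert that into the 2-silyloxydiene F3. This diene is far more nucleophilic, and its silyloxy group on C1 also directs the formyl-bearing carbon to C5. It would be combined with 9 under the catalyst of step 5 to give the adduct F4. Deoxygenation as in step 6, through the tosylhydrazone F5, would give the silyl enol ether F6. CsF with PhNTf2 would turn this into the enol triflate F7, and reduction with Pd(OAc)2, PPh3, HCO2H and Bu3N would replace the triflate by hydrogen to give 12.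

Step 8. The neopentyl alkoxyphosphonium ion may ionise, leading to methyl shift, homoallylic participation of the ring olefin or elimination instead of direct displacement. The fallback sets out from 13 and returns at 14. It separates activation from displacement: Tf2O and pyridine at −78 °C would give the triflate F8, which would be displaced with inversion by Bu4NBr in toluene at low temperature to give 14.

Step 14. Facial selectivity may be poor or reversed if the oxocene reacts through the other tub conformer. The fallback sets out from 19 and returns at 20. NBS in aqueous acetone would give the bromohydrin F9: the bromonium ion forms on the face an electrophilic oxidant prefers and water opens it at the tertiary C13 from the opposite face. K2CO3 in methanol would then close the oxirane by intramolecular SN2 at C14, which places the oxygen on the face opposite to the one the electrophile attacked and gives 20.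

**Further compounds**
F1 | step 5 | tert-butyl (4E,8E)-10-hydroxy-5,9-dimethylundeca-4,8-dienoate (racemic carbinol) | CC(O)/C(C)=C/CC/C(C)=C/CCC(=O)OC(C)(C)C
F2 | step 5 | tert-butyl (4E,8E)-5,9-dimethyl-10-oxoundeca-4,8-dienoate | CC(=O)/C(C)=C/CC/C(C)=C/CCC(=O)OC(C)(C)C
F3 | step 5 | tert-butyl (4E,8E)-5,9-dimethyl-10-{[tri(propan-2-yl)silyl]oxy}undeca-4,8,10-trienoate | C=C(O[Si](C(C)C)(C(C)C)C(C)C)/C(C)=C/CC/C(C)=C/CCC(=O)OC(C)(C)C
F4 | step 5 | 3-{[tri(propan-2-yl)silyl]oxy} analogue of 10 (ring configuration as in 10) | C[C@]1(C=O)[C@H](OC(=O)c2ccccc2)CC(O[Si](C(C)C)(C(C)C)C(C)C)=C(C)[C@H]1CC/C(C)=C/CCC(=O)OC(C)(C)C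
F5 | step 5 | 4-methylbenzenesulfonylhydrazone of F4 | C[C@]1(/C=N/NS(=O)(=O)c2ccc(C)cc2)[C@H](OC(=O)c2ccccc2)CC(O[Si](C(C)C)(C(C)C)C(C)C)=C(C)[C@H]1CC/C(C)=C/CCC(=O)OC(C)(C)C
F6 | step 5 | 3-{[tri(propan-2-yl)silyl]oxy} analogue of 12 (ring configuration as in 12) | CC1(C)[C@H](OC(=O)c2ccccc2)CC(O[Si](C(C)C)(C(C)C)C(C)C)=C(C)[C@H]1CC/C(C)=C/CCC(=O)OC(C)(C)C
F7 | step 5 | 3-(trifluoromethanesulfonyloxy) analogue of 12 (enol triflate, ring configuration as in 12) | CC1(C)[C@H](OC(=O)c2ccccc2)CC(OS(=O)(=O)C(F)(F)F)=C(C)[C@H]1CC/C(C)=C/CCC(=O)OC(C)(C)C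
F8 | step 8 | trifluoromethanesulfonate of 13 | CC1(C)[C@H](OS(=O)(=O)C(F)(F)F)CC=C(C)[C@H]1CC/C(C)=C/CCC(=O)OC(C)(C)C
F9 | step 14 | (13R,14R)-3β,14-dibromo-8α,15-epoxylabdan-13-ol | CC1(C)[C@@H](Br)CC[C@]2(C)[C@H]3CC[C@@](C)(O)[C@H](Br)CO[C@]3(C)CC[C@@H]12
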